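**Retrosynthetic overview**
1. Target 13 ⇐ 11: both prenyl groups go last onto the one free ring-A carbon (C-5), which is masked until then as a 1,3-dithiane so that ring A stays non-aromatic and cannot autoxidise.
2. The C-7' carbinol ⇐ Markovnikov radical hydration of the C6'=C7' alkene of 8, with O2 captured on the equatorial face.
3. Key step: intramolecular Diels–Alder reaction of dienylidene trione 6 (diene ending on the future spiro carbon, vinyl dienophile); it closes the spiro six-membered ring and the cyclopentane together and sets C-1, C-3a' and C-7a'.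
4. 6 ⇐ Knoevenagel condensation of blocked trione 3 with (2E,6R)-8-oxolinalool 5; 5 ⇐ SeO2 oxidation of (R)-linalool, whose carbinol carbon (C-3') is the only bought stereocenter.
5. Ring order: ring A (bought as the arene, dearomatised in step 1), then the six- and five-membered carbocycles in one cycloaddition.

Assumption: ring A is drawn throughout in the enol tautomer of the target SMILES; 1, 4 and trimethylene dithiotosylate are bought; locants follow spiro[cyclohexane-1,5'-indene] (ring A unprimed, hydrindane primed).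

**Step 1**
Reactants: 1 phlorisobutyrophenone
Product: 3 7-hydroxy-8-(2-methylpropanoyl)-1,5-dithiaspiro[5.5]undec-7-ene-9,11-dione, via monosulfenylated thiosulfonate 2 (not isolated)
Conditions: TsS(CH2)3STs (1.05 equiv), KOAc (4 equiv), EtOH, 70 °C
Reagents that add atoms: trimethylene dithiotosylate, Cc1ccc(cc1)S(=O)(=O)SCCCSS(=O)(=O)c1ccc(C)cc1
Why: Double C-sulfenylation with the tethered thiosulfonate (Woodward active-methylene blocking) puts the second sulfur on the same ring carbon, which dearomatises ring A, leaves one ring CH2 as a cyclic 1,3-dione site for step 3 and masks the other nucleophilic carbon until step 6.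

**Step 2**
Reactants: 4 (R)-(−)-linalool
Product: 5 (2E,6R)-6-hydroxy-2,6-dimethylocta-2,7-dienal
Conditions: SeO2 (1.2 equiv), 1,4-dioxane, 80 °C
Reagents that add atoms: selenium dioxide, O=[Se]=O
Why: Riley allylic oxidation (ene reaction, then [2,3]-sigmatropic shift) attacks the (E)-methyl of the trisubstituted alkene and runs on to the (E)-enal, and the tertiary carbinol stereocenter is not touched.

**Step 3**
Reactants: 3 dithioketal-blocked trione; 5 (2E,6R)-8-oxolinalool
Product: 8 (1S,3'R,3a'S,7a'R) spiro[cyclohexene-1,5'-indene] Diels–Alder adduct, via Knoevenagel dienone 6 (not isolated), via 2H-pyran valence tautomer 7 (not isolated)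
Conditions: ethylenediammonium diacetate (10 mol%), toluene, 23 °C, 3 h; then BHT, 165 °C (sealed tube), 24 h
Reagents that add atoms: none
Why: Domino Knoevenagel condensation / intramolecular Diels–Alder reaction: the 1,1-diacyl diene (resting as its 2H-pyran by reversible oxa-6π electrocyclisation) adds to the tethered vinyl group through the tether-anti transition state, which gives the trans ring fusion because the diene methyl clashes with the quaternary carbinol carbon in the syn mode, the (R)-carbinol fixes the alkene face (methyl anti, hydroxyl inside), and the spiro carbon follows from the alkylidene isomer that keeps the more electron-poor ketone (next to the dithioketal) outside and conjugated.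

**Step 4**
Reactants: 8 Diels–Alder adduct
Product: 10 (1S,3'R,3a'S,7'R,7a'R) 3',7'-diol dithioketal, via tertiary hydroperoxide 9 (not isolated)
Conditions: Mn(dpm)3 (dpm = dipivaloylmethanate, 10 mol%), PhSiH3 (2 equiv), O2 (1 atm), i-PrOH/CH2Cl2, 0 °C; then PPh3
Reagents that add atoms: dioxygen, O=O
Why: Mukaiyama hydration by hydrogen-atom transfer puts H on C-6' and the tertiary C-7' radical takes O2 on the equatorial face, away from the axial spiro carbonyl that sits 1,3 to it, so the hydroxyl is equatorial and the methyl axial (7'R); the only alkene present reacts and the blocked ring-A carbon cannot be oxidised.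

**Step 5**
Reactants: 10 3',7'-diol dithioketal
Product: 11 (1R,3'R,3a'S,7'R,7a'R) deblocked spiro trione
Conditions: Raney Ni (W-2), EtOH, 23 °C, argon
Reagents that add atoms: none
Why: Raney nickel desulfurisation cleaves the four C–S bonds and frees the ring-A CH2 without touching ketones or carbinols; no stereocenter is involved (the C-1 descriptor changes from S to R only because the CIP priorities change).

**Step 6**
Reactants: 11 deblocked spiro trione
Product: 13 CNP0273836.1, via monoprenyl trione 12 (not isolated)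
Conditions: prenyl bromide (2.5 equiv), NaOMe (2.5 equiv), MeOH, 0 to 23 °C
Reagents that add atoms: prenyl bromide, CC(C)=CCBr
Why: Double C-alkylation of the vinylogous acid (lupulone-type gem-diprenylation) can only occur at C-5, the one nucleophilic carbon left, and no stereocenter is formed or touched.

**Compound list**
1 | 2-methyl-1-(2,4,6-trihydroxyphenyl)propan-1-one (phlorisobutyrophenone) | CC(C)C(=O)c1c(O)cc(O)cc1O | starting material
2 | S-{3-[(2,4,6-trihydroxy-3-(2-methylpropanoyl)phenyl)sulfanyl]propyl} 4-methylbenzenesulfonothioate | CC(C)C(=O)c1c(O)cc(O)c(SCCCSS(=O)(=O)c2ccc(C)cc2)c1O | intermediate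
3 | 7-hydroxy-8-(2-methylpropanoyl)-1,5-dithiaspiro[5.5]undec-7-ene-9,11-dione | O=C1CC(=O)C(C(=O)C(C)C)=C(O)C12SCCCS2 | intermediate
4 | (3R)-3,7-dimethylocta-1,6-dien-3-ol, (R)-(−)-linalool | C=C[C@](C)(O)CCC=C(C)C | starting material
5 | (2E,6R)-6-hydroxy-2,6-dimethylocta-2,7-dienal | C=C[C@](C)(O)CC/C=C(\C)C=O | intermediate
6 | (10E)-7-hydroxy-10-[(2E,6R)-6-hydroxy-2,6-dimethylocta-2,7-dien-1-ylidene]-8-(2-methylpropanoyl)-1,5-dithiaspiro[5.5]undec-7-ene-9,11-dione | O=C1/C(=C/C(C)=C/CC[C@@](C)(O)C=C)C(=O)C(C(=O)C(C)C)=C(O)C12SCCCS2 | intermediate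
7 | 7-hydroxy-2-[(3R)-3-hydroxy-3-methylpent-4-en-1-yl]-3-methyl-6-(2-methylpropanoyl)spiro[chromene-8,2'-[1,3]dithian]-5(2H)-one, both C-2 epimers | CC(C)C(=O)C1=C(O)C2(SCCCS2)C3=C(C=C(C)C(CC[C@@](C)(O)C=C)O3)C1=O | intermediate
8 | (1S,3'R,3a'S,7a'R)-3',4-dihydroxy-3',7'-dimethyl-3-(2-methylpropanoyl)-5,5-(propane-1,3-diyldisulfanediyl)-1',2',3',3a',4',7a'-hexahydrospiro[cyclohex-3-ene-1,5'-indene]-2,6-dione | S1CCCSC12C(=O)[C@]3(C[C@H]4[C@@H](CC[C@@]4(C)O)C(C)=C3)C(=O)C(C(=O)C(C)C)=C2O | intermediate
9 | (1S,3'R,3a'S,7'R,7a'R)-7'-hydroperoxy-3',4-dihydroxy-3',7'-dimethyl-3-(2-methylpropanoyl)-5,5-(propane-1,3-diyldisulfanediyl)octahydrospiro[cyclohex-3-ene-1,5'-indene]-2,6-dione | S1CCCSC12C(=O)[C@]3(C[C@H]4[C@@H](CC[C@@]4(C)O)[C@](C)(OO)C3)C(=O)C(C(=O)C(C)C)=C2O | intermediate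
10 | (1S,3'R,3a'S,7'R,7a'R)-3',4,7'-trihydroxy-3',7'-dimethyl-3-(2-methylpropanoyl)-5,5-(propane-1,3-diyldisulfanediyl)octahydrospiro[cyclohex-3-ene-1,5'-indene]-2,6-dione | S1CCCSC12C(=O)[C@]3(C[C@H]4[C@@H](CC[C@@]4(C)O)[C@](C)(O)C3)C(=O)C(C(=O)C(C)C)=C2O | intermediate
11 | (1R,3'R,3a'S,7'R,7a'R)-3',4,7'-trihydroxy-3',7'-dimethyl-3-(2-methylpropanoyl)octahydrospiro[cyclohex-3-ene-1,5'-indene]-2,6-dione | C1C(=O)[C@]2(C[C@H]3[C@@H](CC[C@@]3(C)O)[C@](C)(O)C2)C(=O)C(C(=O)C(C)C)=C1O | intermediate
12 | (1R,3'R,3a'S,7'R,7a'R)-3',4,6,7'-tetrahydroxy-3',7'-dimethyl-5-(3-methylbut-2-en-1-yl)-3-(2-methylpropanoyl)octahydrospiro[cyclohexa-3,5-diene-1,5'-inden]-2-one | CC(C)=CCC1=C(O)[C@]2(C[C@H]3[C@@H](CC[C@@]3(C)O)[C@](C)(O)C2)C(=O)C(C(=O)C(C)C)=C1O | intermediate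
13 | (1R,3'R,3a'S,7'R,7a'R)-3',4,7'-trihydroxy-3',7'-dimethyl-5,5-bis(3-methylbut-2-en-1-yl)-3-(2-methylpropanoyl)octahydrospiro[cyclohex-3-ene-1,5'-indene]-2,6-dione (CNP0273836.1) | CC(C)=CCC1(CC=C(C)C)C(=O)[C@]2(C[C@H]3[C@@H](CC[C@@]3(C)O)[C@](C)(O)C2)C(=O)C(C(=O)C(C)C)=C1O | target

**Count and risks**
Total step count: 6. Longest linear sequence: 5 (steps 1, 3, 4, 5, 6).

Most likely to fail, step 3: the diene terminus is fully substituted and electron-poor and the dienophile is an unactivated vinyl group, so the cycloaddition needs about 165 °C. Ring fusion, alkene face and spiro carbon are all set at once; the spiro carbon is the least secure, and its C-1 epimer is the expected main by-product, to be removed by chromatography. The fallback sets out from 3 and 4 and builds the same bonds by radical chemistry. Mn(OAc)3·2H2O and Cu(OAc)2 in AcOH at 50 °C add the ring-A radical to the vinyl terminus of 4, the secondary radical closes 5-exo onto the trisubstituted alkene, and Cu(OAc)2 oxidises the tertiary radical to an isopropenyl group, giving the cyclopentylmethyl trione F1. A second oxidation of F1 with Mn(OAc)3·2H2O under O2 in AcOH, then PPh3, closes the ring-A radical 6-endo onto the isopropenyl group with O2 capture at C-7'. It comes back to the route at 10.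

Second, step 1: the gem-bis-sulfenylation has to beat sulfenylation of the second ring carbon and must dearomatise the ring. The fallback sets out from 1 and 5 and reverses the order. Ethylenediammonium diacetate in toluene at 80 °C gives, by Knoevenagel condensation and oxa-6π electrocyclisation through the 4-hydroxyl, the aromatic 2H-chromene F2, which has only one free ring carbon. Sulfenylation of F2 with trimethylene dithiotosylate and KOAc then dearomatises it. It comes back to the route at 7, which is heated as in step 3.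

Third, step 6: O-prenylation and mono-alkylation can outrun the second C-alkylation at a carbon flanked by two carbonyls. The fallback sets out from 11 and uses neutral Tsuji–Trost alkylation: Pd(PPh3)4 (5 mol%) and prenyl methyl carbonate (CC(C)=CCOC(=O)OC) in THF at 40 °C. The soft triketonate attacks the less hindered allyl terminus, and any O-prenyl ether re-ionises and is funnelled to carbon. It passes through 12 and comes back to the route at 13; it makes no new compound (F0).

**Further compounds**
F1 | step 3 | 7,11-dihydroxy-10-{[(1S,2R,5R)-2-hydroxy-2-methyl-5-(prop-1-en-2-yl)cyclopentyl]methyl}-8-(2-methylpropanoyl)-1,5-dithiaspiro[5.5]undeca-7,10-dien-9-one | OC1=C(C[C@H]2[C@@H](CC[C@@]2(C)O)C(C)=C)C(=O)C(C(=O)C(C)C)=C(O)C13SCCCS3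
F2 | step 1 | 1-{5,7-dihydroxy-2-[(3R)-3-hydroxy-3-methylpent-4-en-1-yl]-3-methyl-2H-chromen-6-yl}-2-methylpropan-1-one, both C-2 epimers | CC(C)C(=O)c1c(O)c2C=C(C)C(CC[C@@](C)(O)C=C)Oc2cc1O
F0 | step 6 | none | none
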